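**Retrosynthetic overview**

1. Ring B is opened last at O5–C6 (Mitsunobu etherification of a C6 alcohol onto the ring A phenol). This leaves ring C as a cis-2-aryl-2,3-dihydrobenzofuran on the hexasubstituted ring D, with the one-carbon branch C6 on C6a.
2. That unit (O11–C11a–C6a–C6b–C10a, with C6 on C6a) is the ring-contracted form of a 2-arylchroman-4-one built on ring D. The C6a–C6b bond is therefore disconnected by Wolff contraction of a 3-diazoflavanone (flavanone C2, C3, C4 become C11a, C6a, C6).
3. The flavanone comes from the chalcone of a ring D acetophenone and a ring A aldehyde. Its C2 (later C11a) is fixed by kinetic resolution of the racemic flavanone through asymmetric transfer hydrogenation.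
4. Ring D ketone: ring E by propargyl ether Claisen rearrangement and electrocyclisation onto the carbon ortho to the acetyl group, then the C10 prenyl group by Stille coupling. Ring A aldehyde: prenyl group by Stille coupling.
5. Ring order: E, the temporary pyranone, C (by contraction), B.

Key step: step 13

Assumption: 5-bromo-2,4-dihydroxybenzaldehyde, 3-chloro-3-methylbut-1-yne and tributyl(3-methylbut-2-en-1-yl)stannane are taken as purchased materials, and the (S,S)-TsDPEN catalyst is taken to follow its usual sense of hydride delivery (4S alcohols from benzo-fused cyclic ketones).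

Flavanone numbering is used for compounds 14–17, 2,3-dihydrobenzofuran numbering (C2 = C11a, C3 = C6a) for 20–22, and pterocarpan numbering from 23 on. "Prenyl" is 3-methylbut-2-en-1-yl, "MOM" is methoxymethyl.

**Step 1**
Reactants: 1 2,4,5-trihydroxyacetophenone
Product: 2 1-[2,5-dihydroxy-4-(methoxymethoxy)phenyl]ethan-1-one
Conditions: MOMCl (1.05 equiv), K2CO3, acetone, 0 °C → rt, Ar
Reagents that add atoms: chloromethyl methyl ether, COCCl
Why: Williamson-type O-alkylation should take place at the 4-OH, which is para to the acetyl group and the most acidic, while the 2-OH is held in a hydrogen bond to the carbonyl and the 5-OH (meta to the acetyl group) is less acidic.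

**Step 2**
Reactants: 2 1-[2,5-dihydroxy-4-(methoxymethoxy)phenyl]ethan-1-one; 3 3-chloro-3-methylbut-1-yne
Product: 4 1-[2-hydroxy-4-(methoxymethoxy)-5-[(2-methylbut-3-yn-2-yl)oxy]phenyl]ethan-1-one
Conditions: K2CO3, KI (cat.), CuI (cat.), acetone, 55 °C, Ar
Reagents that add atoms: none
Why: Copper-catalysed propargylic etherification of the only free, non-chelated phenol (O5) with the tertiary propargylic chloride should give the aryl 1,1-dimethylpropargyl ether, the chelated 2-OH being far less nucleophilic.

**Step 3**
Reactants: 4 1-[2-hydroxy-4-(methoxymethoxy)-5-[(2-methylbut-3-yn-2-yl)oxy]phenyl]ethan-1-one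
Product: 5 1-[2-hydroxy-3-iodo-4-(methoxymethoxy)-5-[(2-methylbut-3-yn-2-yl)oxy]phenyl]ethan-1-one
Conditions: NIS, DMF, 0 °C → rt, dark
Reagents that add atoms: N-iodosuccinimide, O=C1CCC(=O)N1I
Why: Electrophilic aromatic iodination should go to C3, which is ortho to the free phenol and to the MOM ether, whereas C6 is activated by one ether oxygen only and flanked by the acetyl group, and the terminal alkyne does not react with NIS without silver or base.

**Step 4**
Reactants: 5 1-[2-hydroxy-3-iodo-4-(methoxymethoxy)-5-[(2-methylbut-3-yn-2-yl)oxy]phenyl]ethan-1-one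
Product: 6 1-[6-hydroxy-7-iodo-8-(methoxymethoxy)-2,2-dimethyl-2H-chromen-5-yl]ethan-1-one
Conditions: PhNEt2, 150 °C
Reagents that add atoms: none
Why: Aromatic propargyl Claisen rearrangement to the only free ortho carbon (C6 of the acetophenone), tautomerisation to the o-allenylphenol, 1,5-hydrogen shift and oxa-6π electrocyclisation should close ring E as the 2,2-dimethyl-2H-chromene with its carbon arm ortho to the acetyl group.

**Step 5**
Reactants: 6 1-[6-hydroxy-7-iodo-8-(methoxymethoxy)-2,2-dimethyl-2H-chromen-5-yl]ethan-1-one; 7 tributyl(3-methylbut-2-en-1-yl)stannane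
Product: 8 1-[6-hydroxy-8-(methoxymethoxy)-2,2-dimethyl-7-(3-methylbut-2-en-1-yl)-2H-chromen-5-yl]ethan-1-one (ring D ketone)
Conditions: Pd(PPh3)4 (5 mol%), DMF, 90 °C
Reagents that add atoms: none
Why: Stille coupling (oxidative addition of the aryl iodide to zerovalent palladium, transmetalation of the allylic stannane, reductive elimination) should deliver the linear prenyl arene, with the chelated phenol, ketone, MOM ether and chromene left untouched.

**Step 6**
Reactants: 9 5-bromo-2,4-dihydroxybenzaldehyde
Product: 10 5-bromo-2-hydroxy-4-(methoxymethoxy)benzaldehyde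
Conditions: MOMCl (1.05 equiv), K2CO3, acetone, rt
Reagents that add atoms: chloromethyl methyl ether, COCCl
Why: Williamson-type O-alkylation should be selective for the 4-OH (para to the formyl group, ortho to bromine, most acidic), the 2-OH being chelated to the aldehyde.

**Step 7**
Reactants: 10 5-bromo-2-hydroxy-4-(methoxymethoxy)benzaldehyde; 7 tributyl(3-methylbut-2-en-1-yl)stannane
Product: 11 2-hydroxy-4-(methoxymethoxy)-5-(3-methylbut-2-en-1-yl)benzaldehyde
Conditions: Pd(PPh3)4 (5 mol%), DMF, 100 °C
Reagents that add atoms: none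
Why: Stille coupling of the aryl bromide should install the linear prenyl group at C5; it is run before O-allylation so that no allyl aryl ether is exposed to zerovalent palladium together with an allyl nucleophile.

**Step 8**
Reactants: 11 2-hydroxy-4-(methoxymethoxy)-5-(3-methylbut-2-en-1-yl)benzaldehyde
Product: 12 4-(methoxymethoxy)-5-(3-methylbut-2-en-1-yl)-2-(prop-2-en-1-yloxy)benzaldehyde (ring A aldehyde)
Conditions: allyl bromide, K2CO3, DMF, 50 °C
Reagents that add atoms: allyl bromide, C=CCBr
Why: Williamson etherification of the remaining phenol should give an allyl ether that withstands hydroxide, amide base, hydride and light and can later be removed without acid in the presence of the MOM ethers.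

**Step 9**
Reactants: 8 ring D ketone; 12 ring A aldehyde
Product: 13 (E)-1-[6-hydroxy-8-(methoxymethoxy)-2,2-dimethyl-7-prenyl-2H-chromen-5-yl]-3-[4-(methoxymethoxy)-5-prenyl-2-(prop-2-en-1-yloxy)phenyl]prop-2-en-1-one (2'-hydroxychalcone)
Conditions: KOH (50% aq.), EtOH, rt
Reagents that add atoms: none
Why: Claisen–Schmidt condensation of the methyl ketone enolate with the non-enolisable aldehyde, followed by dehydration, should give the E-chalcone, all ethers and alkenes being stable to hydroxide.

**Step 10**
Reactants: 13 2'-hydroxychalcone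
Product: 14 racemic 2-[4-(methoxymethoxy)-5-prenyl-2-(prop-2-en-1-yloxy)phenyl]-7-(methoxymethoxy)-8-prenylchroman-4-one carrying ring E (2,2-dimethyl-2H-pyran) fused across C5–C6 with the pyran oxygen on C6
Conditions: NaOAc, EtOH, reflux
Reagents that add atoms: none
Why: Base-mediated 6-endo oxa-Michael cyclisation of the 2'-phenol onto the enone should give the flavanone, which is favoured at equilibrium because the second ortho substituent twists the chalcone carbonyl out of conjugation; C2 forms as a racemate.

**Step 11**
Reactants: 14 racemic flavanone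
Product: 15 (2R)-2-[4-(methoxymethoxy)-5-prenyl-2-(prop-2-en-1-yloxy)phenyl]-7-(methoxymethoxy)-8-prenylchroman-4-one carrying ring E fused across C5–C6 (2R-flavanone)
Conditions: Cp*RhCl[(S,S)-TsDPEN] (1 mol%), HCO2H/Et3N (5:2), EtOAc, rt, stopped near 50–55% conversion
Reagents that add atoms: none
Why: Noyori-type asymmetric transfer hydrogenation used as a kinetic resolution: the (S,S) catalyst forms 4S alcohols, which is the matched cis-selective reduction only for the 2S flavanone, so that enantiomer should be consumed as the (2S,4S)-cis-flavan-4-ol while the 2R ketone 15, whose C2 becomes C11a, remains and is separated by chromatography; isolated alkenes, MOM and allyl ethers are inert to the metal hydride.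

**Step 12**
Reactants: 15 2R-flavanone
Product: 17 (2S)-3-diazo-2-[4-(methoxymethoxy)-5-prenyl-2-(prop-2-en-1-yloxy)phenyl]-7-(methoxymethoxy)-8-prenylchroman-4-one carrying ring E fused across C5–C6 (same spatial arrangement at C2 as 15; the descriptor changes because the diazo carbon outranks the aryl group), via 3-trifluoroacetylflavanone 16 (not isolated)
Conditions: LiHMDS, THF, −78 °C; CF3CO2CH2CF3, −78 °C; aq. NH4Cl; then 4-acetamidobenzenesulfonyl azide, Et3N, H2O (1 equiv), MeCN, rt
Reagents that add atoms: 4-acetamidobenzenesulfonyl azide, CC(=O)Nc1ccc(cc1)S(=O)(=O)N=[N+]=[N-] (the N2 unit of 17); 2,2,2-trifluoroethyl trifluoroacetate, O=C(OCC(F)(F)F)C(F)(F)F (the trifluoroacetyl group of 16 only)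
Why: Detrifluoroacetylative diazo transfer (Danheiser protocol): the kinetic lithium enolate at C3 is acylated at −78 °C, where β-elimination of the ring D phenoxide should be slow, and the resulting 1,3-diketone transfers its trifluoroacetyl group to the sulfonamide while C3 takes up N2, leaving C2 untouched.

**Step 13**
Reactants: 17 3-diazoflavanone; 18 methanol (also the solvent)
Product: 20 methyl (2R,3S)-2-[4-(methoxymethoxy)-5-prenyl-2-(prop-2-en-1-yloxy)phenyl]-2,3-dihydrobenzofuran-3-carboxylate with 2,3-cis configuration, bearing on ring D the fused ring E, the MOM ether and the prenyl group (rings C, D and E complete), via ring-contracted ketene 19 (not isolated)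
Conditions: hν (LED, 400–450 nm), MeOH/THF (4:1), 0–20 °C, degassed
Reagents that add atoms: none
Why: Excitation of the diazo ketone, which the ring locks s-cis, expels N2 in concert with the 1,2-shift of the ring D carbon C6b from the carbonyl carbon to the diazo carbon, so the C6a–C6b bond forms and the pyranone contracts to ketene 19 without a free carbene that could undergo 1,2-hydride shift to the flavone or O–H insertion. The closest known reaction type is the photochemical Wolff ring contraction of cyclic 2-diazo ketones, including 3-diazochroman-4-ones to 2,3-dihydrobenzofuran-3-carboxylates. Ring C is not closed from an open chain but arises by contraction of the six-membered ring through this 1,2-aryl shift, the old carbonyl carbon leaving the ring as C6. Methanol adds to the ketene, and the resulting ester enol is protonated at C6a on the face anti to the C11a aryl group, which allylic strain with the exocyclic enol pushes pseudo-axial, so the kinetic product should be the cis ester (new stereocentre C6a controlled by C11a). C11a is not touched, and the base-free medium avoids epimerisation to the more stable trans ester. The step needs migration over carbene chemistry and excitation of the diazo chromophore only: the locked geometry secures the first, and light of 400–450 nm, which ring E (a photochromic 2,2-dimethylchromene) and the aryl allyl ether do not absorb, secures the second.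

**Step 14**
Reactants: 20 cis methyl ester
Product: 21 [(2R,3R)-2-[4-(methoxymethoxy)-5-prenyl-2-(prop-2-en-1-yloxy)phenyl]-2,3-dihydrobenzofuran-3-yl]methanol with ring D substituents and ring E as in 20 (C6 alcohol, 2,3-cis)
Conditions: DIBAL-H (3 equiv), CH2Cl2, −78 → 0 °C
Reagents that add atoms: none
Why: Hydride reduction of the ester to the primary alcohol with a Lewis-acidic, non-basic reagent at low temperature should not enolise C6a, so the cis relationship is fixed once C6 is at the alcohol level.

**Step 15**
Reactants: 21 C6 alcohol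
Product: 22 2-[(2R,3R)-3-(hydroxymethyl)-2,3-dihydrobenzofuran-2-yl]-5-(methoxymethoxy)-4-prenylphenol with ring D substituents and ring E as in 20 (phenol–alcohol diol)
Conditions: Pd(PPh3)4 (5 mol%), morpholine, THF, rt
Reagents that add atoms: none
Why: Tsuji–Trost deallylation: zerovalent palladium ionises only the allyl aryl ether, morpholine traps the allyl cation equivalent, and the C-prenyl groups, chromene, MOM ethers and primary alcohol cannot form a π-allyl complex under these conditions.

**Step 16**
Reactants: 22 phenol–alcohol diol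
Product: 23 (6aR,11aR)-3,9-bis(methoxymethoxy)-2,10-diprenylpterocarpan carrying ring E fused across C7–C8 with the pyran oxygen on C8 (bis-MOM lespecyrtin E3)
Conditions: PPh3, DIAD, THF, 0 °C → rt, 0.01 M
Reagents that add atoms: none
Why: Intramolecular Mitsunobu etherification: the primary C6 alcohol is activated as the alkoxyphosphonium ion and displaced by the ring A phenoxide in a 6-exo-tet closure of ring B, which is possible only for the cis isomer and touches neither stereocentre.

**Step 17**
Reactants: 23 bis-MOM lespecyrtin E3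
Product: 25 lespecyrtin E3, (6aR,11aR)-3,9-dihydroxy-2,10-diprenylpterocarpan with ring E fused across C7–C8, via bis(trimethylsilyl) ether 24 (not isolated)
Conditions: TMSOTf, 2,2′-bipyridyl, MeCN, 0 °C → rt; then H2O
Reagents that add atoms: none
Why: Cleavage of aromatic MOM ethers with the TMSOTf–2,2′-bipyridyl complex runs through aryl silyl ethers that hydrolyse on addition of water, with no free protic acid present, so the prenyl groups next to the liberated phenols, the chromene and the acid-labile benzylic C11a–O11 bond should survive.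

**Compound list**

1 | 2,4,5-trihydroxyacetophenone | CC(=O)c1cc(O)c(O)cc1O | starting material
2 | 1-[2,5-dihydroxy-4-(methoxymethoxy)phenyl]ethan-1-one | CC(=O)c1cc(O)c(OCOC)cc1O | intermediate
3 | 3-chloro-3-methylbut-1-yne | CC(C)(Cl)C#C | starting material
4 | 1-[2-hydroxy-4-(methoxymethoxy)-5-[(2-methylbut-3-yn-2-yl)oxy]phenyl]ethan-1-one | CC(=O)c1cc(OC(C)(C)C#C)c(OCOC)cc1O | intermediate
5 | 1-[2-hydroxy-3-iodo-4-(methoxymethoxy)-5-[(2-methylbut-3-yn-2-yl)oxy]phenyl]ethan-1-one | CC(=O)c1cc(OC(C)(C)C#C)c(OCOC)c(I)c1O | intermediate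
6 | 1-[6-hydroxy-7-iodo-8-(methoxymethoxy)-2,2-dimethyl-2H-chromen-5-yl]ethan-1-one | CC(=O)c1c(O)c(I)c(OCOC)c2OC(C)(C)C=Cc12 | intermediate
7 | tributyl(3-methylbut-2-en-1-yl)stannane | CCCC[Sn](CCCC)(CCCC)CC=C(C)C | starting material
8 | 1-[6-hydroxy-8-(methoxymethoxy)-2,2-dimethyl-7-(3-methylbut-2-en-1-yl)-2H-chromen-5-yl]ethan-1-one (ring D ketone) | CC(=O)c1c(O)c(CC=C(C)C)c(OCOC)c2OC(C)(C)C=Cc12 | intermediate
9 | 5-bromo-2,4-dihydroxybenzaldehyde | O=Cc1cc(Br)c(O)cc1O | starting material
10 | 5-bromo-2-hydroxy-4-(methoxymethoxy)benzaldehyde | O=Cc1cc(Br)c(OCOC)cc1O | intermediate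
11 | 2-hydroxy-4-(methoxymethoxy)-5-(3-methylbut-2-en-1-yl)benzaldehyde | O=Cc1cc(CC=C(C)C)c(OCOC)cc1O | intermediate
12 | 4-(methoxymethoxy)-5-(3-methylbut-2-en-1-yl)-2-(prop-2-en-1-yloxy)benzaldehyde (ring A aldehyde) | O=Cc1cc(CC=C(C)C)c(OCOC)cc1OCC=C | intermediate
13 | (E)-2'-hydroxychalcone from 8 and 12 | O=C(/C=C/c1cc(CC=C(C)C)c(OCOC)cc1OCC=C)c1c(O)c(CC=C(C)C)c(OCOC)c2OC(C)(C)C=Cc12 | intermediate
14 | racemic flavanone built on ring D (ring E fused at C5–C6, 7-OMOM, 8-prenyl, 2-aryl = ring A) | O=C1CC(c2cc(CC=C(C)C)c(OCOC)cc2OCC=C)Oc2c(CC=C(C)C)c(OCOC)c3OC(C)(C)C=Cc3c12 | intermediate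
15 | (2R)-flavanone | O=C1C[C@H](c2cc(CC=C(C)C)c(OCOC)cc2OCC=C)Oc2c(CC=C(C)C)c(OCOC)c3OC(C)(C)C=Cc3c12 | intermediate
16 | (2R)-3-(trifluoroacetyl)flavanone (C3 not defined, largely enolised) | O=C1C(C(=O)C(F)(F)F)[C@H](c2cc(CC=C(C)C)c(OCOC)cc2OCC=C)Oc2c(CC=C(C)C)c(OCOC)c3OC(C)(C)C=Cc3c12 | intermediate
17 | (2S)-3-diazoflavanone (key-step precursor) | O=C1C(=[N+]=[N-])[C@H](c2cc(CC=C(C)C)c(OCOC)cc2OCC=C)Oc2c(CC=C(C)C)c(OCOC)c3OC(C)(C)C=Cc3c12 | intermediate
18 | methanol | CO | starting material
19 | ring-contracted ketene (C11a configuration retained) | O=C=C1c2c3c(c(OCOC)c(CC=C(C)C)c2O[C@H]1c1cc(CC=C(C)C)c(OCOC)cc1OCC=C)OC(C)(C)C=C3 | intermediate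
20 | methyl (2R,3S)-cis-2-aryl-2,3-dihydrobenzofuran-3-carboxylate, rings C, D and E complete (key-step product) | COC(=O)[C@H]1c2c3c(c(OCOC)c(CC=C(C)C)c2O[C@H]1c1cc(CC=C(C)C)c(OCOC)cc1OCC=C)OC(C)(C)C=C3 | intermediate
21 | (2R,3R)-cis-3-(hydroxymethyl)-2-aryl-2,3-dihydrobenzofuran, allyl ether retained | OC[C@H]1c2c3c(c(OCOC)c(CC=C(C)C)c2O[C@H]1c1cc(CC=C(C)C)c(OCOC)cc1OCC=C)OC(C)(C)C=C3 | intermediate
22 | (2R,3R)-cis phenol–alcohol diol | OC[C@H]1c2c3c(c(OCOC)c(CC=C(C)C)c2O[C@H]1c1cc(CC=C(C)C)c(OCOC)cc1O)OC(C)(C)C=C3 | intermediate
23 | (6aR,11aR)-3,9-bis(methoxymethoxy) pterocarpan (bis-MOM lespecyrtin E3) | CC(C)=CCc1cc2c(cc1OCOC)OC[C@H]1c3c4c(c(OCOC)c(CC=C(C)C)c3O[C@@H]21)OC(C)(C)C=C4 | intermediate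
24 | (6aR,11aR)-3,9-bis(trimethylsilyloxy) pterocarpan | CC(C)=CCc1cc2c(cc1O[Si](C)(C)C)OC[C@H]1c3c4c(c(O[Si](C)(C)C)c(CC=C(C)C)c3O[C@@H]21)OC(C)(C)C=C4 | intermediate
25 | lespecyrtin E3, (6aR,11aR) | CC(C)=CCc1cc2c(cc1O)OC[C@H]1c3c4c(c(O)c(CC=C(C)C)c3O[C@@H]21)OC(C)(C)C=C4 | target

**Step count**

Total: 17 steps. Longest linear sequence: 14 steps (steps 1–5, then 9–17); steps 6–8 form the ring A branch.

**Steps most likely to fail**

Step 13. The ester enol may be protonated partly on the wrong face, or the cis ester may epimerise on handling, so that trans ester forms, which cannot close ring B. The fallback sets out from 20, taken as the mixture of C6a epimers. Deallylation with Pd(PPh3)4 and morpholine in THF would give the free-phenol methyl ester F1. Warming F1 with catalytic DBU in toluene at 80 °C over 5 Å molecular sieves would epimerise the trans ester through its enolate, and since only the cis epimer can acylate the ring A phenol, the material would collect as the cis-fused lactone F2 while the sieves take up the methanol. Reduction of F2 with LiBH4 in THF at 0 °C would give the phenol–alcohol diol, and the route is rejoined at 22.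

Step 12. The flavanone enolate may open by β-elimination of the ring D phenoxide to the chalcone, and reversible opening at the trifluoroacetyl stage would erode the C2 configuration. The fallback sets out from 15 and avoids the amide base. Condensation with N,N-dimethylformamide dimethyl acetal (neat, 80 °C) through the neutral enol would give the 3-(dimethylaminomethylidene)flavanone F3. Diazo transfer to this enaminone with 4-acetamidobenzenesulfonyl azide in MeCN at rt would then expel the N-sulfonylformamidine and return to the route at 17.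

Step 11. The rate difference between the enantiomers may be too small, or reduction too slow, because the carbonyl is flanked by the peri vinyl carbon of ring E. The fallback sets out from 14 and resolves at the alcohol level. NaBH4 in MeOH/THF at 0 °C would give the racemic cis-flavan-4-ol F4 (hydride anti to the 2-aryl group). Acylation with vinyl acetate and Burkholderia cepacia lipase in MTBE at 30 °C should, by the Kazlauskas rule, acylate the 4R alcohol to the (2R,4R)-acetate F5, which is separated from the unreacted (2S,4S)-alcohol. Methanolysis of F5 (K2CO3, MeOH) would give the (2R,4R)-flavan-4-ol F6, and oxidation with Dess–Martin periodinane and NaHCO3 in CH2Cl2 would return to the route at 15.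

**Further compounds**

F1 | step 13 | free-phenol methyl ester, (2R) with C3 as epimer mixture (deallylated 20) | COC(=O)C1c2c3c(c(OCOC)c(CC=C(C)C)c2O[C@H]1c1cc(CC=C(C)C)c(OCOC)cc1O)OC(C)(C)C=C3
F2 | step 13 | cis-fused lactone, (6aS,11aR)-3,9-bis(methoxymethoxy)-6-oxopterocarpan with ring E and both prenyl groups | CC(C)=CCc1cc2c(cc1OCOC)OC(=O)[C@H]1c3c4c(c(OCOC)c(CC=C(C)C)c3O[C@@H]21)OC(C)(C)C=C4
F3 | step 12 | 3-(dimethylaminomethylidene)flavanone, C2 configured as in 15 | O=C1C(=CN(C)C)[C@H](c2cc(CC=C(C)C)c(OCOC)cc2OCC=C)Oc2c(CC=C(C)C)c(OCOC)c3OC(C)(C)C=Cc3c12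
F4 | step 11 | racemic cis-flavan-4-ol (relative configuration shown, both enantiomers present) | O[C@@H]1C[C@H](c2cc(CC=C(C)C)c(OCOC)cc2OCC=C)Oc2c(CC=C(C)C)c(OCOC)c3OC(C)(C)C=Cc3c12
F5 | step 11 | (2R,4R)-cis-flavan-4-yl acetate | CC(=O)O[C@@H]1C[C@H](c2cc(CC=C(C)C)c(OCOC)cc2OCC=C)Oc2c(CC=C(C)C)c(OCOC)c3OC(C)(C)C=Cc3c12
F6 | step 11 | (2R,4R)-cis-flavan-4-ol | O[C@@H]1C[C@H](c2cc(CC=C(C)C)c(OCOC)cc2OCC=C)Oc2c(CC=C(C)C)c(OCOC)c3OC(C)(C)C=Cc3c12
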